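**Retrosynthetic overview**
1. Target 15 ⇐ 14 by diimide saturation of three C=C bonds. 14 ⇐ 10 + two molecules of 13 by double cross-metathesis, so both pyridylalkyl chains come from one alkenylpyridine. 10 ⇐ 8 ⇐ 7 by N-deprotection and N-alkylation with 6-bromohex-1-ene.
2. Key disconnection: the C5–C6 bond of the carbocycle. Fused bicycle 7 (cyclopentene C5=C6, vinyl on C3) ⇐ bridged 7-allyl-2-oxa-3-azabicyclo[2.2.1]hept-5-ene 6 by ring-rearrangement metathesis (ring closure onto the strained alkene, which opens the bridged ring).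
3. Enabling feature: on the 1,2-oxazolidine ring of the target, the C3 side chain, the C3a–C4 bond and the C6a–C6 bond are all cis. This is the imprint of a nitroso–cyclopentadiene cycloadduct: C3 and C6a are its bridgeheads, C3a is its one-carbon bridge carrying a syn allyl group (C4, C5), and the first side-chain carbon and C6 are its two alkene carbons.
4. 6 ⇐ sodium cyclopentadienide + allyl bromide + BocN=O (nitroso Diels–Alder reaction, anti to allyl). The chiral catalyst of step 2 sorts the racemate, so the absolute configuration is set in the key step.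
5. Ring order: the 1,2-oxazolidine ring first (step 1, inside the bridged bicycle, C–O and C–N bonds), the carbocycle second (step 2, C5–C6).

Key step: step 2

Remark (assumption): the sense of induction of the molybdenum catalyst in step 2 cannot be predicted with confidence; whichever antipode of the biphenolate delivers the drawn series is used, as judged from the first run. The alkenes made in step 6 are drawn E; E/Z mixtures are expected and converge in step 7.

**Step 1**
Reactants: 1 sodium cyclopentadienide; 2 allyl bromide; 3 tert-butyl N-hydroxycarbamate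
Product: 6 racemic tert-butyl (1S*,4R*,7S*)-7-(prop-2-en-1-yl)-2-oxa-3-azabicyclo[2.2.1]hept-5-ene-3-carboxylate, via 5-allylcyclopenta-1,3-diene 4 (not isolated), via tert-butyl nitrosoformate 5 (not isolated)
Conditions: 1 + 2, THF, −78 to −40 °C; then 3, Bu4NIO4, CH2Cl2, −40 to 0 °C
Reagents that add atoms: none
Why: C-alkylation of cyclopentadienide gives the 5-allyl diene, which is trapped below the temperature of its 1,5-hydrogen shift in a nitroso Diels–Alder reaction with the acylnitroso compound made by periodate oxidation; the dienophile adds anti to the allyl group, so allyl ends up syn to the new C5=C6 bond and the relative configuration at C1, C4 and C7 is fixed (racemate).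

**Step 2**
Reactants: 6
Product: 7 tert-butyl (3S,3aS,6aR)-3-ethenyl-3,3a,4,6a-tetrahydro-1H-cyclopenta[c][1,2]oxazole-1-carboxylate
Conditions: Mo(=N-2,6-iPr2C6H3)(=CHCMe2Ph)[3,3'-tBu2-5,5',6,6'-Me4-biphenyl-2,2'-diolate] (5 mol%; enantiopure, of the hand that gives 7), C6H6 (0.05 M), 22 °C, N2; chromatographic separation from the regioisomer
Reagents that add atoms: none
Why: Proposed new method: the hexavalent molybdenum alkylidene exchanges onto the terminal allyl alkene, the tethered alkylidene adds to the exo face of the strained C5=C6 bond, and cycloreversion opens the bicycle, so the cyclopentene closes by bonding the allyl CH carbon to the alkene carbon next to the N-bearing bridgehead (five-membered carbocycle by ring-closing metathesis, driven by release of norbornene-type strain) while the other alkene carbon becomes the vinyl group on C3; the closest known reactions are ring-rearrangement metathesis of nitroso Diels–Alder adducts with achiral ruthenium catalysts and molybdenum-catalysed asymmetric ring-opening/ring-closing metathesis of meso norbornenes carrying tethered alkenes. No stereocentre is created: C1, C7 and C4 of 6 become C3, C3a and C6a of 7 unchanged, and the cis ring fusion and all-cis relation follow from the bridged geometry. The selectivity needed is between the two alkene carbons, which differ only in lying next to the N- or the O-bridgehead; the substrate is nearly mirror-symmetric about the plane through C7 and the midpoint of the N–O bond and has no bias of its own, so the chiral catalyst is expected to choose the carbon by its position in space, closing onto the N-side carbon in the (1S,4R,7S) enantiomer (giving 7) and onto the O-side carbon in the other enantiomer (giving the cyclopenta[d] regioisomer); this regiodivergent resolution limits 7 to half of 6 and makes its enantiomeric purity equal to the site selectivity of the catalyst. Chemoselectivity comes from the substrate: only the syn allyl group can reach the ring alkene, the same group slows intermolecular ring-opening, and strain release makes ring-opening irreversible.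

**Step 3**
Reactants: 7
Product: 8 (3S,3aS,6aR)-3-ethenyl-3,3a,4,6a-tetrahydro-1H-cyclopenta[c][1,2]oxazole
Conditions: CF3CO2H, CH2Cl2, 0 °C; aq. NaHCO3 (product volatile, kept in solution)
Reagents that add atoms: none
Why: Acidolysis of the tert-butyl carbamate (Boc removal) should leave the N–O bond, both alkenes and the three stereocentres untouched.

**Step 4**
Reactants: 8; 9 6-bromohex-1-ene
Product: 10 (3S,3aS,6aR)-3-ethenyl-1-(hex-5-en-1-yl)-3,3a,4,6a-tetrahydro-1H-cyclopenta[c][1,2]oxazole
Conditions: K2CO3, NaI (10 mol%), MeCN, 70 °C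
Reagents that add atoms: none
Why: SN2 N-alkylation of the N–H isoxazolidine, whose nitrogen is a good nucleophile (alpha effect), by a primary bromide; no stereocentre is involved.

**Step 5**
Reactants: 11 3-methylpyridine; 12 7-bromohept-1-ene
Product: 13 3-(oct-7-en-1-yl)pyridine
Conditions: LDA (1.05 equiv), THF/DMPU, −78 °C; then 12, −78 °C to rt
Reagents that add atoms: none
Why: Lateral lithiation of 3-picoline and SN2 alkylation of the picolyl anion by the primary bromide, the standard entry to 3-alkylpyridines.

**Step 6**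
Reactants: 10; 13 (6 equiv)
Product: 14 (3S,3aS,6aR)-3-[(1E)-8-(pyridin-3-yl)oct-1-en-1-yl]-1-[(5E)-12-(pyridin-3-yl)dodec-5-en-1-yl]-3,3a,4,6a-tetrahydro-1H-cyclopenta[c][1,2]oxazole
Conditions: TsOH·H2O (1.05 equiv per basic nitrogen), second-generation Hoveyda–Grubbs catalyst RuCl2(H2IMes)(=CH-C6H4-2-OiPr) (2 × 5 mol%), CH2Cl2, 40 °C, argon sparge; aq. NaHCO3
Reagents that add atoms: none
Why: Double olefin cross-metathesis of the two terminal alkenes of 10 with excess 13, with the pyridine and isoxazolidine nitrogens masked as tosylate salts so they do not bind ruthenium; C1'–C8' of the C3 chain and C5'–C12' of the N chain both come from 13, and the stereocentres are not touched.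

**Step 7**
Reactants: 14
Product: 15 (3S,3aS,6aR)-3-[8-(pyridin-3-yl)octyl]-1-[12-(pyridin-3-yl)dodecyl]hexahydro-1H-cyclopenta[c][1,2]oxazole (target)
Conditions: TsNHNH2 (excess, in portions), NaOAc, DME/H2O, reflux
Reagents that add atoms: none
Why: Diimide made in the flask should transfer hydrogen to the three unpolarised C=C bonds (ring C5=C6 and both chain alkenes) and, unlike catalytic hydrogenation, leave the N–O bond and the pyridines intact; no stereocentre is affected.

**Compound list**
1 | sodium cyclopentadienide | [Na+].[CH-]1C=CC=C1 | starting material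
2 | allyl bromide (3-bromoprop-1-ene) | C=CCBr | starting material
3 | tert-butyl N-hydroxycarbamate | CC(C)(C)OC(=O)NO | starting material
4 | 5-allylcyclopenta-1,3-diene | C=CCC1C=CC=C1 | intermediate (not isolated)
5 | tert-butyl nitrosoformate | CC(C)(C)OC(=O)N=O | intermediate (not isolated)
6 | racemic tert-butyl (1S*,4R*,7S*)-7-(prop-2-en-1-yl)-2-oxa-3-azabicyclo[2.2.1]hept-5-ene-3-carboxylate (both enantiomers written) | CC(C)(C)OC(=O)N1O[C@H]2C=C[C@@H]1[C@@H]2CC=C.CC(C)(C)OC(=O)N1O[C@@H]2C=C[C@H]1[C@H]2CC=C | intermediate
7 | tert-butyl (3S,3aS,6aR)-3-ethenyl-3,3a,4,6a-tetrahydro-1H-cyclopenta[c][1,2]oxazole-1-carboxylate | CC(C)(C)OC(=O)N1O[C@@H](C=C)[C@H]2CC=C[C@H]21 | intermediate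
8 | (3S,3aS,6aR)-3-ethenyl-3,3a,4,6a-tetrahydro-1H-cyclopenta[c][1,2]oxazole | N1O[C@@H](C=C)[C@H]2CC=C[C@H]21 | intermediate
9 | 6-bromohex-1-ene | C=CCCCCBr | starting material
10 | (3S,3aS,6aR)-3-ethenyl-1-(hex-5-en-1-yl)-3,3a,4,6a-tetrahydro-1H-cyclopenta[c][1,2]oxazole | C=CCCCCN1O[C@@H](C=C)[C@H]2CC=C[C@H]21 | intermediate
11 | 3-methylpyridine | Cc1cccnc1 | starting material
12 | 7-bromohept-1-ene | C=CCCCCCBr | starting material
13 | 3-(oct-7-en-1-yl)pyridine | C=CCCCCCCc1cccnc1 | intermediate
14 | (3S,3aS,6aR)-3-[(1E)-8-(pyridin-3-yl)oct-1-en-1-yl]-1-[(5E)-12-(pyridin-3-yl)dodec-5-en-1-yl]-3,3a,4,6a-tetrahydro-1H-cyclopenta[c][1,2]oxazole | c1cc(CCCCCC/C=C/CCCCN2O[C@@H](/C=C/CCCCCCc3cccnc3)[C@H]3CC=C[C@H]32)cnc1 | intermediate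
15 | (3S,3aS,6aR)-3-[8-(pyridin-3-yl)octyl]-1-[12-(pyridin-3-yl)dodecyl]hexahydro-1H-cyclopenta[c][1,2]oxazole | c1cncc(CCCCCCCCCCCCN2O[C@@H](CCCCCCCCc3cccnc3)[C@H]3CCC[C@H]32)c1 | target

**Step count**
Total: 7 steps. Longest linear sequence: 6 steps (1, 2, 3, 4, 6, 7).

**Steps most likely to fail**

Step 2 (Proposed new method). What may go wrong: the catalyst may discriminate poorly between the two alkene carbons, so that 7 is formed with low enantiomeric purity, or the molybdenum alkylidene may be deactivated by the N-acyl-N-alkoxy group. Fallback, from 6 back to 7: the racemate 6 is resolved by preparative chromatography on a chiral stationary phase to give tert-butyl (1S,4R,7S)-7-(prop-2-en-1-yl)-2-oxa-3-azabicyclo[2.2.1]hept-5-ene-3-carboxylate F1. Ring-rearrangement metathesis of F1 with the achiral second-generation Grubbs catalyst RuCl2(H2IMes)(PCy3)(=CHPh) under ethylene (CH2Cl2, rt) is a reaction type known for nitroso cycloadducts. It should give 7 together with its regioisomer tert-butyl (3R,3aS,6aS)-3-ethenyl-3,3a,4,6a-tetrahydro-2H-cyclopenta[d][1,2]oxazole-2-carboxylate F2, from which 7 is separated on silica. The absolute configuration then comes from the resolution and the regiochemistry from separation, not from catalyst control.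

Step 1. What may go wrong: 1,5-hydrogen shift of diene 4 to the 1- and 2-allyl isomers, proton exchange between 4 and cyclopentadienide leading to dialkylation, or consumption of the oxidant by residual cyclopentadienide while the nitroso compound is being generated. Fallback, from 1 and 2 back to 6: the cold solution of 4 is treated at −78 to −30 °C in Et2O/EtOH with the pre-formed, oxidant-free dienophile 1-chloro-1-nitrosocyclohexane F3 (from cyclohexanone oxime and tert-butyl hypochlorite). The primary adduct, racemic 3-(1-chlorocyclohexyl)-7-(prop-2-en-1-yl)-2-oxa-3-azabicyclo[2.2.1]hept-5-ene F4, is solvolysed in the flask to racemic (1S*,4R*,7S*)-7-(prop-2-en-1-yl)-2-oxa-3-azabicyclo[2.2.1]hept-5-ene hydrochloride F5, which precipitates. F5 is converted into 6 with Boc2O and aqueous NaHCO3.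

Step 6. What may go wrong: sequestration of ruthenium by the basic nitrogens despite protonation, slow cross-metathesis at the hindered allylic C3 vinyl group while 13 homodimerises, or ring-opening and ring-rearrangement of the cyclopentene through the alkylidene formed at the C3 side chain. Fallback, from 7 back to 14: the hindered cross-metathesis is run first on the non-basic carbamate 7 with the tosylate salt of 13 (same catalyst) to give tert-butyl (3S,3aS,6aR)-3-[(1E)-8-(pyridin-3-yl)oct-1-en-1-yl]-3,3a,4,6a-tetrahydro-1H-cyclopenta[c][1,2]oxazole-1-carboxylate F6. Boc removal with CF3CO2H gives (3S,3aS,6aR)-3-[(1E)-8-(pyridin-3-yl)oct-1-en-1-yl]-3,3a,4,6a-tetrahydro-1H-cyclopenta[c][1,2]oxazole F7. N-alkylation with 9 (K2CO3, MeCN) gives (3S,3aS,6aR)-1-(hex-5-en-1-yl)-3-[(1E)-8-(pyridin-3-yl)oct-1-en-1-yl]-3,3a,4,6a-tetrahydro-1H-cyclopenta[c][1,2]oxazole F8. A single cross-metathesis of the unhindered hexenyl terminus of F8 with 13 then gives 14.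

**Further compounds**
F1 | step 2 | tert-butyl (1S,4R,7S)-7-(prop-2-en-1-yl)-2-oxa-3-azabicyclo[2.2.1]hept-5-ene-3-carboxylate | CC(C)(C)OC(=O)N1O[C@H]2C=C[C@@H]1[C@@H]2CC=C
F2 | step 2 | tert-butyl (3R,3aS,6aS)-3-ethenyl-3,3a,4,6a-tetrahydro-2H-cyclopenta[d][1,2]oxazole-2-carboxylate | CC(C)(C)OC(=O)N1O[C@H]2C=CC[C@H]2[C@H]1C=C
F3 | step 1 | 1-chloro-1-nitrosocyclohexane | O=NC1(Cl)CCCCC1
F4 | step 1 | racemic 3-(1-chlorocyclohexyl)-7-(prop-2-en-1-yl)-2-oxa-3-azabicyclo[2.2.1]hept-5-ene (both enantiomers written) | ClC1(CCCCC1)N1O[C@H]2C=C[C@@H]1[C@@H]2CC=C.ClC1(CCCCC1)N1O[C@@H]2C=C[C@H]1[C@H]2CC=C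
F5 | step 1 | racemic (1S*,4R*,7S*)-7-(prop-2-en-1-yl)-2-oxa-3-azabicyclo[2.2.1]hept-5-ene hydrochloride (both enantiomers written) | Cl.N1O[C@H]2C=C[C@@H]1[C@@H]2CC=C.Cl.N1O[C@@H]2C=C[C@H]1[C@H]2CC=C
F6 | step 6 | tert-butyl (3S,3aS,6aR)-3-[(1E)-8-(pyridin-3-yl)oct-1-en-1-yl]-3,3a,4,6a-tetrahydro-1H-cyclopenta[c][1,2]oxazole-1-carboxylate | CC(C)(C)OC(=O)N1O[C@@H](/C=C/CCCCCCc2cccnc2)[C@H]2CC=C[C@H]21
F7 | step 6 | (3S,3aS,6aR)-3-[(1E)-8-(pyridin-3-yl)oct-1-en-1-yl]-3,3a,4,6a-tetrahydro-1H-cyclopenta[c][1,2]oxazole | N1O[C@@H](/C=C/CCCCCCc2cccnc2)[C@H]2CC=C[C@H]21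
F8 | step 6 | (3S,3aS,6aR)-1-(hex-5-en-1-yl)-3-[(1E)-8-(pyridin-3-yl)oct-1-en-1-yl]-3,3a,4,6a-tetrahydro-1H-cyclopenta[c][1,2]oxazole | C=CCCCCN1O[C@@H](/C=C/CCCCCCc2cccnc2)[C@H]2CC=C[C@H]21
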